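**Retrosynthetic overview**
1. Target 12 ⇐ aryl silyl ether 11 ⇐ diol 10 (primary-selective acetylation) ⇐ diacetal 9 (hydrolysis). The two CH2O arms stay distinct (exocyclic ester carbon vs ring CH2O) until the tiglate is in place.
2. 9 ⇐ alcohol 8 ⇐ ester 7 (ester → CH2OH → tiglate).
3. Key disconnection: the C(aryl)–C(quaternary) bond of 7 ⇒ enolate 6 + aryl iodide 3, joined in a light-driven radical-chain (SRN1) arylation. The new centre is controlled by the 5,6-ketal centres.
4. 5 ⇐ methyl (S)-glycerate acetonide 4 (the only bought stereocentre) + 2,2,3,3-tetramethoxybutane; 3 ⇐ 4-methoxy-2-methylphenol 1 (silylation, iodination).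
5. Rings: the arene is bought; the only ring made is the temporary 1,4-dioxane (step 3), opened again in step 7.

Assumption: the target is read as the (R)-carbinol carrying an (E)-2-methylbut-2-enoate (tiglate); 1, 4, 2,2,3,3-tetramethoxybutane and tigloyl chloride are taken as catalogue chemicals.
Note: the C-2 descriptor alternates along 7–10 only through CIP priority changes; no bond to that centre is broken after step 4.

**Step 1**
Reactants: 1 4-methoxy-2-methylphenol
Product: 2 (4-methoxy-2-methylphenoxy)triisopropylsilane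
Conditions: TIPSCl, imidazole, DMF, rt
Reagents that add atoms: chlorotriisopropylsilane CC(C)[Si](Cl)(C(C)C)C(C)C
Why: Phenol silylation (silyl ether formation) masks the oxidisable, H-donating hydroquinone-type OH for the radical step and the later acylations.

**Step 2**
Reactants: 2 (4-methoxy-2-methylphenoxy)triisopropylsilane
Product: 3 (5-iodo-4-methoxy-2-methylphenoxy)triisopropylsilane
Conditions: NIS, TFA (cat.), MeCN, 0 °C → rt
Reagents that add atoms: N-iodosuccinimide O=C1CCC(=O)N1I
Why: Electrophilic aromatic iodination goes to C-5, which is ortho to OMe and para to the methyl group, while the bulky OTIPS shields C-6.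

**Step 3**
Reactants: 4 methyl (4S)-2,2-dimethyl-1,3-dioxolane-4-carboxylate
Product: 5 methyl (2S,5S,6S)-5,6-dimethoxy-5,6-dimethyl-1,4-dioxane-2-carboxylate
Conditions: 2,2,3,3-tetramethoxybutane, CSA (cat.), MeOH, reflux
Reagents that add atoms: 2,2,3,3-tetramethoxybutane COC(C)(OC)C(C)(OC)OC
Why: Acid-catalysed trans-ketalisation to the butane-2,3-diacetal under thermodynamic control puts CO2Me equatorial and both anomerically stabilised OMe groups axial, so the bought (S)-centre sets the two ketal centres (5S,6S).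

**Step 4**
Reactants: 5 methyl (2S,5S,6S)-5,6-dimethoxy-5,6-dimethyl-1,4-dioxane-2-carboxylate; 3 (5-iodo-4-methoxy-2-methylphenoxy)triisopropylsilane
Product: 7 methyl (2R,5S,6S)-5,6-dimethoxy-2-[2-methoxy-4-methyl-5-(triisopropylsilyloxy)phenyl]-5,6-dimethyl-1,4-dioxane-2-carboxylate, via potassium ester enolate 6 (not isolated)
Conditions: KHMDS, THF, −78 °C; then 3, NH3(l)/THF, hν (350 nm, Pyrex), −50 °C
Reagents that add atoms: none
Why: Proposed new method: photostimulated SRN1 α-arylation of an α,β-dialkoxy ester enolate with stereochemical relay – light-induced electron transfer in the enolate·ArI pair gives iodide and the aryl σ-radical, which adds to the exocyclic enolate carbon of 6 from the equatorial face anti to the syn-axial 6-OMe (aryl equatorial, CO2Me axial, new centre R), and the product radical anion reduces the next ArI to carry the chain; the ring oxygen β to the enolate is gauche to the π-system, so E1cB ring opening should be slow at −50 °C; the closest known chemistry is the photostimulated SRN1 arylation of ketone, amide and simple ester enolates (tertiary ones included) and the alkyl-halide alkylation of diacetal-locked enolates, neither of which has been shown for aryl transfer to this enolate class or for setting an oxygenated quaternary stereocentre.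

**Step 5**
Reactants: 7 methyl (2R,5S,6S)-5,6-dimethoxy-2-[2-methoxy-4-methyl-5-(triisopropylsilyloxy)phenyl]-5,6-dimethyl-1,4-dioxane-2-carboxylate
Product: 8 [(2S,5S,6S)-5,6-dimethoxy-2-[2-methoxy-4-methyl-5-(triisopropylsilyloxy)phenyl]-5,6-dimethyl-1,4-dioxan-2-yl]methanol
Conditions: LiAlH4, THF, 0 °C
Reagents that add atoms: none
Why: Hydride reduction of the ester to the primary alcohol leaves the ketals, the aryl silyl ether and the quaternary centre untouched.

**Step 6**
Reactants: 8 [(2S,5S,6S)-5,6-dimethoxy-2-[2-methoxy-4-methyl-5-(triisopropylsilyloxy)phenyl]-5,6-dimethyl-1,4-dioxan-2-yl]methanol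
Product: 9 [(2R,5S,6S)-5,6-dimethoxy-2-[2-methoxy-4-methyl-5-(triisopropylsilyloxy)phenyl]-5,6-dimethyl-1,4-dioxan-2-yl]methyl (E)-2-methylbut-2-enoate
Conditions: tigloyl chloride, pyridine, DMAP (cat.), CH2Cl2, 0 °C → rt
Reagents that add atoms: (E)-2-methylbut-2-enoyl chloride C/C=C(\C)C(Cl)=O
Why: DMAP-catalysed O-acylation of the only free hydroxyl, with pyridine rather than a trialkylamine to avoid ketene formation and E/Z or deconjugative isomerisation of the tiglate.

**Step 7**
Reactants: 9 [(2R,5S,6S)-5,6-dimethoxy-2-[2-methoxy-4-methyl-5-(triisopropylsilyloxy)phenyl]-5,6-dimethyl-1,4-dioxan-2-yl]methyl (E)-2-methylbut-2-enoate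
Product: 10 (2R)-2,3-dihydroxy-2-[2-methoxy-4-methyl-5-(triisopropylsilyloxy)phenyl]propyl (E)-2-methylbut-2-enoate
Conditions: TFA/H2O (9:1), 0 °C, 10 min
Reagents that add atoms: none
Why: Acid hydrolysis of the diacetal cleaves only at the ketal carbons, so the C–O bond at the stereocentre is not broken, and the two β-oxygen substituents disfavour benzylic ionisation during the short cold exposure.

**Step 8**
Reactants: 10 (2R)-2,3-dihydroxy-2-[2-methoxy-4-methyl-5-(triisopropylsilyloxy)phenyl]propyl (E)-2-methylbut-2-enoate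
Product: 11 (2R)-3-acetoxy-2-hydroxy-2-[2-methoxy-4-methyl-5-(triisopropylsilyloxy)phenyl]propyl (E)-2-methylbut-2-enoate
Conditions: Ac2O, pyridine, CH2Cl2, 0 °C
Reagents that add atoms: acetic anhydride CC(=O)OC(C)=O
Why: Chemoselective acetylation of the primary over the tertiary benzylic alcohol (no DMAP, 0 °C) under conditions too mild for 1,3-migration of the tiglate, which would erode the ee.

**Step 9**
Reactants: 11 (2R)-3-acetoxy-2-hydroxy-2-[2-methoxy-4-methyl-5-(triisopropylsilyloxy)phenyl]propyl (E)-2-methylbut-2-enoate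
Product: 12 (2R)-3-acetoxy-2-hydroxy-2-(5-hydroxy-2-methoxy-4-methylphenyl)propyl (E)-2-methylbut-2-enoate
Conditions: TBAF, AcOH, THF, 0 °C
Reagents that add atoms: none
Why: Fluoride-mediated cleavage of the aryl silyl ether, buffered with AcOH so that no basic acyl migration or transesterification occurs.

**Compound list**
1 | 4-methoxy-2-methylphenol | COc1ccc(O)c(C)c1 | starting material
2 | (4-methoxy-2-methylphenoxy)triisopropylsilane | COc1ccc(O[Si](C(C)C)(C(C)C)C(C)C)c(C)c1 | intermediate
3 | (5-iodo-4-methoxy-2-methylphenoxy)triisopropylsilane | COc1cc(C)c(O[Si](C(C)C)(C(C)C)C(C)C)cc1I | intermediate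
4 | methyl (4S)-2,2-dimethyl-1,3-dioxolane-4-carboxylate | COC(=O)[C@@H]1COC(C)(C)O1 | starting material
5 | methyl (2S,5S,6S)-5,6-dimethoxy-5,6-dimethyl-1,4-dioxane-2-carboxylate | COC(=O)[C@@H]1CO[C@](C)(OC)[C@@](C)(OC)O1 | intermediate
6 | potassium enolate of 5 (5S,6S; not isolated) | [K+].COC([O-])=C1CO[C@](C)(OC)[C@@](C)(OC)O1 | intermediate
7 | methyl (2R,5S,6S)-5,6-dimethoxy-2-[2-methoxy-4-methyl-5-(triisopropylsilyloxy)phenyl]-5,6-dimethyl-1,4-dioxane-2-carboxylate | COC(=O)[C@@]1(c2cc(O[Si](C(C)C)(C(C)C)C(C)C)c(C)cc2OC)CO[C@](C)(OC)[C@@](C)(OC)O1 | intermediate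
8 | [(2S,5S,6S)-5,6-dimethoxy-2-[2-methoxy-4-methyl-5-(triisopropylsilyloxy)phenyl]-5,6-dimethyl-1,4-dioxan-2-yl]methanol | OC[C@@]1(c2cc(O[Si](C(C)C)(C(C)C)C(C)C)c(C)cc2OC)CO[C@](C)(OC)[C@@](C)(OC)O1 | intermediate
9 | [(2R,5S,6S)-5,6-dimethoxy-2-[2-methoxy-4-methyl-5-(triisopropylsilyloxy)phenyl]-5,6-dimethyl-1,4-dioxan-2-yl]methyl (E)-2-methylbut-2-enoate | C/C=C(\C)C(=O)OC[C@@]1(c2cc(O[Si](C(C)C)(C(C)C)C(C)C)c(C)cc2OC)CO[C@](C)(OC)[C@@](C)(OC)O1 | intermediate
10 | (2R)-2,3-dihydroxy-2-[2-methoxy-4-methyl-5-(triisopropylsilyloxy)phenyl]propyl (E)-2-methylbut-2-enoate | C/C=C(\C)C(=O)OC[C@](O)(CO)c1cc(O[Si](C(C)C)(C(C)C)C(C)C)c(C)cc1OC | intermediate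
11 | (2R)-3-acetoxy-2-hydroxy-2-[2-methoxy-4-methyl-5-(triisopropylsilyloxy)phenyl]propyl (E)-2-methylbut-2-enoate | C/C=C(\C)C(=O)OC[C@](O)(COC(C)=O)c1cc(O[Si](C(C)C)(C(C)C)C(C)C)c(C)cc1OC | intermediate
12 | (2R)-3-acetoxy-2-hydroxy-2-(5-hydroxy-2-methoxy-4-methylphenyl)propyl (E)-2-methylbut-2-enoate | C/C=C(\C)C(=O)OC[C@](O)(COC(C)=O)c1cc(O)c(C)cc1OC | target

**Step count and risks**
Total steps: 9. Longest linear sequence: 8 (1 → 12 through steps 1, 2 and 4–9; the branch from 4 is 7 steps).

Step 4 (proposed new arylation) is the most likely to fail. The aryl radical may abstract a C-3 hydrogen from the enolate and give the reduced arene, coupling at the hindered tetrasubstituted carbon may be slow, or the enolate may ring-open. The fallback sets out from 5 (with an aryl bromide made from 2) and returns at 7. Brominate 2 with NBS in MeCN to (5-bromo-4-methoxy-2-methylphenoxy)triisopropylsilane F1. Deprotonate 5 with LiHMDS at −78 °C to the lithium enolate F2 and transmetalate with ZnCl2 to the chlorozinc enolate F3. Couple F3 with F1 under Pd(dba)2/Q-Phos in THF at rt; this is the thermal Pd-catalysed α-arylation of zinc ester enolates, known to give quaternary α-aryl esters. The same face bias should apply, giving 7.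

Step 7 (diacetal hydrolysis on the electron-rich tertiary benzylic system) is the second risk. Ionisation at the benzylic carbon, possibly assisted by the neighbouring tiglate carbonyl, would racemise the centre. The fallback sets out from 7 and returns at 10. Hydrolyse the diacetal at the ester stage with TFA/H2O, where the α-ester blocks benzylic ionisation, to methyl (2R)-2,3-dihydroxy-2-[2-methoxy-4-methyl-5-(triisopropylsilyloxy)phenyl]propanoate F4. Re-protect with 2,2-dimethoxypropane/PPTS as methyl (4R)-4-[2-methoxy-4-methyl-5-(triisopropylsilyloxy)phenyl]-2,2-dimethyl-1,3-dioxolane-4-carboxylate F5. Reduce with LiAlH4 to [(4S)-4-[2-methoxy-4-methyl-5-(triisopropylsilyloxy)phenyl]-2,2-dimethyl-1,3-dioxolan-4-yl]methanol F6. Acylate with tigloyl chloride/pyridine to [(4R)-4-[2-methoxy-4-methyl-5-(triisopropylsilyloxy)phenyl]-2,2-dimethyl-1,3-dioxolan-4-yl]methyl (E)-2-methylbut-2-enoate F7. Remove the acetonide with 80% aqueous AcOH at rt, far milder than the diacetal cleavage, to reach 10.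

Step 2 (regioselective iodination) is the third risk, since some iodination ortho to the silyloxy group (C-6) would give an inseparable isomer. The fallback sets out from 1 and returns at 3. Acetylate 1 with Ac2O/pyridine to 4-methoxy-2-methylphenyl acetate F8, in which the weakly donating acetoxy group leaves OMe as the only strong director. Iodinate with NIS/TFA to 5-iodo-4-methoxy-2-methylphenyl acetate F9. Cleave the acetate with K2CO3/MeOH to 5-iodo-4-methoxy-2-methylphenol F10, then silylate with TIPSCl/imidazole to 3.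

**Further compounds**
F1 | step 4 | (5-bromo-4-methoxy-2-methylphenoxy)triisopropylsilane | COc1cc(C)c(O[Si](C(C)C)(C(C)C)C(C)C)cc1Br
F2 | step 4 | lithium enolate of 5 | [Li+].COC([O-])=C1CO[C@](C)(OC)[C@@](C)(OC)O1
F3 | step 4 | chlorozinc enolate of 5 | COC(O[Zn]Cl)=C1CO[C@](C)(OC)[C@@](C)(OC)O1
F4 | step 7 | methyl (2R)-2,3-dihydroxy-2-[2-methoxy-4-methyl-5-(triisopropylsilyloxy)phenyl]propanoate | COC(=O)[C@@](O)(c1cc(O[Si](C(C)C)(C(C)C)C(C)C)c(C)cc1OC)CO
F5 | step 7 | methyl (4R)-4-[2-methoxy-4-methyl-5-(triisopropylsilyloxy)phenyl]-2,2-dimethyl-1,3-dioxolane-4-carboxylate | COC(=O)[C@@]1(c2cc(O[Si](C(C)C)(C(C)C)C(C)C)c(C)cc2OC)COC(C)(C)O1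
F6 | step 7 | [(4S)-4-[2-methoxy-4-methyl-5-(triisopropylsilyloxy)phenyl]-2,2-dimethyl-1,3-dioxolan-4-yl]methanol | OC[C@@]1(c2cc(O[Si](C(C)C)(C(C)C)C(C)C)c(C)cc2OC)COC(C)(C)O1
F7 | step 7 | [(4R)-4-[2-methoxy-4-methyl-5-(triisopropylsilyloxy)phenyl]-2,2-dimethyl-1,3-dioxolan-4-yl]methyl (E)-2-methylbut-2-enoate | C/C=C(\C)C(=O)OC[C@@]1(c2cc(O[Si](C(C)C)(C(C)C)C(C)C)c(C)cc2OC)COC(C)(C)O1
F8 | step 2 | 4-methoxy-2-methylphenyl acetate | COc1ccc(OC(C)=O)c(C)c1
F9 | step 2 | 5-iodo-4-methoxy-2-methylphenyl acetate | COc1cc(C)c(OC(C)=O)cc1I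
F10 | step 2 | 5-iodo-4-methoxy-2-methylphenol | COc1cc(C)c(O)cc1I
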